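(The numbers of this flask belong to no real substance.)

By the reading at 5.0 s the fork of J is long past: its half-life by the step to Q alone is 0.041 s, and the scheme gives J.E no way out.

J 0.0020 M; Z 0.62 mM (held); time 5.0 s

    Z ⇌ E, rate k1*(csat - [E]) (k1 = 11 s⁻¹, csat = 0.62 mM)
    J + E → J.E (k2 = 25000 M⁻¹ s⁻¹)
    J → Q (k3 = 17 s⁻¹)
    2 J → J2 (k4 = 0.057 M⁻¹ s⁻¹)
    2 E → E2 (k5 = 110 M⁻¹ s⁻¹)
    E ⇌ D (K6 = 5.4, k6 = 0.20 s⁻¹)

- percent here means J units held: one J2 counts as two
- two of one species on the left: rate k times its square, two consumed each time
- at the start none of E is dissolved
- run time (flask): 5.0 s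

- J.E at 5.0 s, in percent of the J charged
- the change that raises the amount of J.E at 5.0 s, in percent of the J charged most ("none" if none brings more than 2 percentage points) (west / north / none)
- amount of J.E at 5.0 s, in percent of the J charged, after west

- west: doubling the saturation concentration of Z, all else as stated
- north: doubling the transfer coefficient of step 1, all else as stated

I follow one J in the flask. It leaves to Q at 17 s⁻¹, or to J.E at 25000 M⁻¹ s⁻¹ times cE. With J at cJ, E relaxes at 11 s⁻¹ plus 25000 M⁻¹ s⁻¹ times cJ, which is 61.0 s⁻¹ for J as charged, faster than J dies. So I balance E's making against its use, and cE is 6.82 mM s⁻¹ divided by that relaxation rate. The pairing of J (2.28 × 10⁻⁴ s⁻¹) and of E (0.136 s⁻¹) are far slower than the loss of J, and E's loss to D has a half-life of 3.5 s, so I drop them.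

My table has three rows, each giving cE and the chance of capture. With J as charged, cE is 0.112 mM and the chance is 14.1%. With J at half its charge, cE is 0.189 mM. With cJ at zero, cE is 0.62 mM and the chance is 47.7%.

Reading down, the chance climbs, but the bottom row is the limit of cJ at zero, where no J stands at the fork. So the middle row stands for the average over the J spent, and I carry the capture chance at half-spent J, the selectivity of the fork, 21.8%. Late on, E follows at 11 s⁻¹, slower than J dies, and it starts at zero, so I expect this to lie high. The same row gives 35.8% for west and 29.9% for north, so I choose west.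

The forecast gives 16.5%, west and 26.4%: “West doubles the source without adding a sink”.

The flask reads 16.6%. West gains 10 percentage points, more than the 7 points for north, and gives 26.6%. My 21.8% does lie high, by 5.2 points. In the neighbouring flask, charged with 0.0050 M of J, the same row gives cE of 0.0928 mM and a chance of 12.0%, lower than the flask's 21.8%. That neighbour reads 12.1% as J.E and 87.9% as Q at 5.00 s.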